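Cuts: the C14–C15 single bond (between the CH of the C13-methylated alkene and the CH of the unbranched C15=C15′ alkene, mid-nonaene) divides the target into a C21 ε-ring half and a C19 furanoid half; further cuts at C11=C12, O–C8, C8–H and C8–C9 (furanoid half) and at C11′=C12′ and C9′=C10′ (ε half).
Forward, ε half: (R)-α-ionone is extended by two Horner–Wadsworth–Emmons/nitrile-reduction cycles to (R)-α-retinal and homologated to the C21 terminal alkyne (C15′≡C15–H).
Forward, furanoid half: β-cyclogeraniol → 5,6-epoxide → ethynyl epoxide → enyne (Sonogashira) → 5-hydroxy-6,7-allene (SN2′ hydride) → 2,5-dihydrofuran ring O/C5/C6/C7/C8 (5-endo cycloisomerisation) → enal → C19 trienyl iodide (iodine on C14).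
Union (last step): C15 is an unsubstituted chain terminus, so it can be carried as an alkyne CH, and C14 is the lone CH of the C13=C14 alkene, so it can be carried as an alkenyl iodide; hydroboration of the alkyne and Suzuki–Miyaura coupling in one flask set the 15E alkene and make C14–C15 under basic conditions that spare the acid-labile, doubly allylic C8–O bond of the dihydrofuran ring; no protecting group is used.
Stereochemistry: C6′ from (R)-α-ionone; C5 from a Sharpless epoxidation with D-(−)-diethyl tartrate; C8 by relay epoxide C6–O → allene axis (anti SN2′) → C8 (chirality transfer on ring closure); alkene geometries from E-selective olefinations, stereodefined C4 reagents and stereoretentive couplings.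

Key step: step 19

Assumption: (R)-(+)-α-ionone is bought in enantiomerically pure form and carries C6′ through unchanged; the other starting materials are catalogue chemicals.

Step 1
Reactants: 1 (R)-α-ionone; 2 diethyl cyanomethylphosphonate
Product: 3 (2E,4E)-3-methyl-5-[(1R)-2,6,6-trimethylcyclohex-2-en-1-yl]penta-2,4-dienenitrile
Conditions: 2, NaH, THF, 0 °C; then 1, 0 °C to rt
Reagents that add atoms: none
Why: Horner–Wadsworth–Emmons olefination of the methyl ketone by the pre-formed, weakly basic cyanomethylphosphonate anion should give mainly the 9′E nitrile (the 9′Z isomer is removed by chromatography) and leaves the γ-CH stereocentre C6′ untouched because the carbanion is consumed by carbonyl addition.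

Step 2
Reactants: 3 C15 dienenitrile
Product: 5 (2E,4E)-3-methyl-5-[(1R)-2,6,6-trimethylcyclohex-2-en-1-yl]penta-2,4-dienal, via N-diisobutylalumanyl aldimine 4 (not isolated)
Conditions: iBu2AlH (1.3 equiv), hexane/CH2Cl2, −78 °C; then wet silica gel, 0 °C
Reagents that add atoms: water, O
Why: Nitrile-to-aldehyde reduction, in which iBu2AlH adds once to the C≡N bond, the N-aluminated aldimine is stable at −78 °C, and mild hydrolysis releases the dienal with both alkene geometries and C6′ unchanged.

Step 3
Reactants: 5 C15 dienal; 6 diethyl [(2E)-3-cyano-2-methylprop-2-en-1-yl]phosphonate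
Product: 7 (2E,4E,6E,8E)-3,7-dimethyl-9-[(1R)-2,6,6-trimethylcyclohex-2-en-1-yl]nona-2,4,6,8-tetraenenitrile
Conditions: 6, NaH, THF, 0 °C; then 5, 0 °C to rt, dark
Reagents that add atoms: none
Why: Horner–Wadsworth–Emmons olefination with the γ-stabilised carbanion of the C5 nitrile phosphonate forms the 11′E alkene and brings in the 13′E alkene, the minor 13′Z isomer being removed by chromatography or crystallisation.

Step 4
Reactants: 7 (R)-α-retinonitrile
Product: 9 (2E,4E,6E,8E)-3,7-dimethyl-9-[(1R)-2,6,6-trimethylcyclohex-2-en-1-yl]nona-2,4,6,8-tetraenal, via N-diisobutylalumanyl aldimine 8 (not isolated)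
Conditions: iBu2AlH (1.3 equiv), CH2Cl2, −78 °C; then wet silica gel, 0 °C, dark
Reagents that add atoms: water, O
Why: The same nitrile-to-aldehyde reduction as in step 2 should give (R)-α-retinal without disturbing the tetraene geometry or C6′.

Step 5
Reactants: 9 (R)-α-retinal
Product: 10 (6R)-6-[(1E,3E,5E,7E)-3,7-dimethyldeca-1,3,5,7-tetraen-9-yn-1-yl]-1,5,5-trimethylcyclohex-1-ene
Conditions: Me3SiCHN2, LiN(iPr)2, THF, −78 °C; then 9, −78 °C to rt, dark
Reagents that add atoms: trimethylsilyldiazomethane, C[Si](C)(C)C=[N+]=[N-]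
Why: Colvin homologation, in which lithiated trimethylsilyldiazomethane adds to the aldehyde, Peterson-type loss of Me3SiOLi gives a diazoalkene, and loss of N2 with 1,2-hydride shift of the alkylidene carbene gives the terminal alkyne without conjugate addition to the polyenal.

Step 6
Reactants: 11 prop-2-yn-1-ol
Product: 13 (2E)-3-iodo-2-methylprop-2-en-1-ol, via alkenylalane 12 (not isolated)
Conditions: AlMe3 (3 equiv), Cp2ZrCl2 (0.25 equiv), CH2Cl2, 0 °C to rt; then I2, THF, −30 to 0 °C; aq. K2CO3
Reagents that add atoms: trimethylaluminium, C[Al](C)C; iodine, I-I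
Why: Negishi carboalumination, in which zirconium-catalysed syn addition of Me–Al across the alkyne puts the methyl group on the internal carbon and aluminium on the terminal carbon, and iodinolysis with retention gives the E alkenyl iodide.

Step 7
Reactants: 13 (2E)-3-iodo-2-methylprop-2-en-1-ol
Product: 14 (1E)-3-bromo-1-iodo-2-methylprop-1-ene
Conditions: CBr4, PPh3, CH2Cl2, 0 °C
Reagents that add atoms: carbon tetrabromide, BrC(Br)(Br)Br
Why: Appel reaction, in which the alkoxyphosphonium ion of the primary allylic alcohol is displaced by bromide while the alkenyl iodide is inert.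

Step 8
Reactants: 14 allylic bromide
Product: 15 diethyl [(2E)-3-iodo-2-methylprop-2-en-1-yl]phosphonate
Conditions: P(OEt)3, neat, 100 °C
Reagents that add atoms: triethyl phosphite, CCOP(OCC)OCC
Why: Michaelis–Arbuzov reaction, in which the phosphite displaces the primary allylic bromide and bromide dealkylates the phosphonium ion, the sp2 C–I bond being inert to SN2 attack.

Step 9
Reactants: 16 ethyl acetoacetate
Product: 17 ethyl (2E)-3-{[(trifluoromethyl)sulfonyl]oxy}but-2-enoate
Conditions: Tf2O, aq. Me4NOH, hexanes, 5 °C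
Reagents that add atoms: trifluoromethanesulfonic anhydride, O=S(=O)(OS(=O)(=O)C(F)(F)F)C(F)(F)F
Why: O-Triflation of the β-keto ester enolate, which with the non-chelating tetramethylammonium counter-ion reacts in its extended form and should give the E enol triflate (triflate trans to the ester).

Step 10
Reactants: 17 enol triflate ester
Product: 18 (2E)-4-hydroxybut-2-en-2-yl trifluoromethanesulfonate
Conditions: iBu2AlH (2.2 equiv), CH2Cl2, −78 °C
Reagents that add atoms: none
Why: iBu2AlH reduces the ester to the primary allylic alcohol at −78 °C and leaves the enol triflate and the alkene geometry intact.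

Step 11
Reactants: 19 β-cyclogeraniol
Product: 20 [(1R,6R)-2,2,6-trimethyl-7-oxabicyclo[4.1.0]heptan-1-yl]methanol
Conditions: tBuOOH, Ti(OiPr)4 (10 mol %), D-(−)-diethyl tartrate (12 mol %), 4 Å MS, CH2Cl2, −20 °C
Reagents that add atoms: tert-butyl hydroperoxide, CC(C)(C)OO
Why: Sharpless asymmetric epoxidation, in which the titanium–D-(−)-tartrate catalyst delivers oxygen to the face of the tetrasubstituted alkene that gives the (1R,6R) epoxide, fixing C5 of the target as R under reagent control.

Step 12
Reactants: 20 epoxy alcohol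
Product: 21 (1S,6R)-2,2,6-trimethyl-7-oxabicyclo[4.1.0]heptane-1-carbaldehyde
Conditions: Pr4N[RuO4] (5 mol %), N-methylmorpholine N-oxide, 4 Å MS, CH2Cl2, rt
Reagents that add atoms: none
Why: Ley–Griffith oxidation under neutral conditions takes the primary alcohol to the aldehyde without opening the epoxide, and the aldehyde has no α-hydrogen to epimerise.

Step 13
Reactants: 21 epoxy aldehyde
Product: 22 (1R,6R)-1-ethynyl-2,2,6-trimethyl-7-oxabicyclo[4.1.0]heptane
Conditions: dimethyl (1-diazo-2-oxopropyl)phosphonate, K2CO3, MeOH, 0 °C to rt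
Reagents that add atoms: dimethyl (1-diazo-2-oxopropyl)phosphonate, CC(=O)C(=[N+]=[N-])P(=O)(OC)OC
Why: Ohira–Bestmann variant of the Seyferth–Gilbert homologation, in which the diazomethylphosphonate anion formed in methanol adds to the non-enolisable aldehyde and the derived alkylidene carbene rearranges to the terminal alkyne with the epoxide intact.

Step 14
Reactants: 22 ethynyl epoxide; 18 hydroxy enol triflate
Product: 23 (2E)-3-methyl-5-[(1R,6R)-2,2,6-trimethyl-7-oxabicyclo[4.1.0]heptan-1-yl]pent-2-en-4-yn-1-ol
Conditions: Pd(PPh3)4 (5 mol %), CuI (10 mol %), iPr2NH, THF, rt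
Reagents that add atoms: none
Why: Sonogashira coupling, in which zerovalent palladium inserts into the enol triflate C–O bond with retention of the E geometry and couples with the copper acetylide, which should be faster than ionisation of the hindered, fully substituted propargylic epoxide.

Step 15
Reactants: 23 epoxy enynol
Product: 25 (2E)-5-[(2R)-2-hydroxy-2,6,6-trimethylcyclohexylidene]-3-methylpenta-2,4-dien-1-ol (aS allene), via bis-silyl ether 24 (not isolated)
Conditions: CuCl (5 mol %), IPr·HCl (5 mol %), NaOtBu (12 mol %), (EtO)2MeSiH (3 equiv), toluene, 0 °C to rt; then 2 M NaOH, MeOH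
Reagents that add atoms: none
Why: Copper hydride SN2′ reduction of a propargyl oxirane, in which syn addition of Cu–H across C7≡C8 (hydrogen to C8) followed by anti elimination of the C6–O bond delivers hydride anti to the departing oxygen, so the epoxide configuration is relayed into the aS allene axis (chain on the face of the C5 hydroxy group, H-8 on the face of the C5 methyl group) while the C5–O bond and its R configuration are kept.

Step 16
Reactants: 25 allenic diol
Product: 26 (2E)-3-[(2R,7aR)-4,4,7a-trimethyl-2,4,5,6,7,7a-hexahydro-1-benzofuran-2-yl]but-2-en-1-ol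
Conditions: AuCl3 (2 mol %), 2,2′-bipyridine (3 mol %), THF, rt, dark
Reagents that add atoms: none
Why: Gold-catalysed 5-endo cycloisomerisation of an α-hydroxyallene, in which the C5 oxygen adds to C8 of the gold-activated C7=C8 bond within the plane of the cyclohexylidene unit and protodeauration follows, so the allene axis is transferred to C8 as R (H-8 cis to the C5 methyl group), with bipyridine and THF tempering the Lewis acidity that could ionise the new doubly allylic C8–O bond.

Step 17
Reactants: 26 furanoid allylic alcohol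
Product: 27 (2E)-3-[(2R,7aR)-4,4,7a-trimethyl-2,4,5,6,7,7a-hexahydro-1-benzofuran-2-yl]but-2-enal
Conditions: MnO2 (20 equiv), CH2Cl2, rt
Reagents that add atoms: none
Why: MnO2 oxidises only the allylic primary alcohol to the E enal under neutral conditions that do not enolise towards C8.

Step 18
Reactants: 27 furanoid enal; 15 iodoallyl phosphonate
Product: 28 (2R,7aR)-2-[(2E,4E,6E)-7-iodo-6-methylhepta-2,4,6-trien-2-yl]-4,4,7a-trimethyl-2,4,5,6,7,7a-hexahydro-1-benzofuran
Conditions: 15, LiN(SiMe3)2, THF, −78 °C; then 27, −78 to 0 °C, dark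
Reagents that add atoms: none
Why: Horner–Wadsworth–Emmons olefination, in which the lithiated allylic phosphonate adds to the aldehyde at −78 °C faster than it can remove the γ-hydrogen at C8, gives the 11E alkene and carries the 13E iodoalkene in unchanged.

Step 19
Reactants: 10 C21 terminal alkyne; 28 C19 trienyl iodide
Product: 30 (5R,8R,6′R)-5,8-epoxy-5,8-dihydro-β,ε-carotene (CNP0168410.1), via alkenyl pinacol boronate 29 (not isolated)
Conditions: 10, pinacolborane (1.2 equiv), Cp2Zr(H)Cl (10 mol %), Et3N (10 mol %), CH2Cl2, rt, dark; evaporate; then 28 (0.9 equiv), Pd(PPh3)4 (8 mol %), TlOEt (1.8 equiv), THF/H2O 3:1, rt, dark, argon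
Reagents that add atoms: none
Why: The zirconium hydride adds syn to the only terminal C≡C–H of 10 (metal on C15) and σ-bond metathesis with pinacolborane releases the (E)-alkenylboronate 29; zerovalent palladium then inserts into the C14–I bond of 28 with retention, TlOEt turns the boronate into the ate complex that transfers C15 to palladium, and reductive elimination forms the C14–C15 bond with both alkene geometries intact. The closest known reaction type is the Suzuki–Miyaura diene synthesis from an alkyne-derived alkenylboron and an alkenyl iodide, run here as hydroboration and coupling in one flask so that the air- and light-sensitive pentaenylboron is never isolated. No ring is closed and no stereocentre is created; the step defines the C15=C15′ geometry (syn addition of B–H) and carries over the 13E geometry of the iodide. It needs chemoselective hydrometalation of the alkyne in the presence of six C=C bonds, secured by the unhindered sp C–H terminus and the low reactivity of di- and trisubstituted conjugated alkenes towards the zirconium hydride, and cross-coupling over homocoupling, secured by forming the boron partner before the iodide is added. The basic medium is chosen because the dihydrofuran ring carries a doubly allylic C8–O bond that ionises, and so epimerises C8, under acid; C5, C8 and C6′ are spectators.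

Compound list
1 | (R)-α-ionone, (3E)-4-[(1R)-2,6,6-trimethylcyclohex-2-en-1-yl]but-3-en-2-one | CC1=CCCC(C)(C)[C@H]1/C=C/C(C)=O | starting material
2 | diethyl cyanomethylphosphonate | CCOP(=O)(CC#N)OCC | starting material
3 | (2E,4E)-3-methyl-5-[(1R)-2,6,6-trimethylcyclohex-2-en-1-yl]penta-2,4-dienenitrile | CC1=CCCC(C)(C)[C@H]1/C=C/C(C)=C/C#N | intermediate
4 | N-diisobutylalumanyl aldimine of 5 | CC1=CCCC(C)(C)[C@H]1/C=C/C(C)=C/C=N[Al](CC(C)C)CC(C)C | intermediate
5 | (2E,4E)-3-methyl-5-[(1R)-2,6,6-trimethylcyclohex-2-en-1-yl]penta-2,4-dienal | CC1=CCCC(C)(C)[C@H]1/C=C/C(C)=C/C=O | intermediate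
6 | diethyl [(2E)-3-cyano-2-methylprop-2-en-1-yl]phosphonate (commercial material, mainly E) | CCOP(=O)(C/C(C)=C/C#N)OCC | starting material
7 | (2E,4E,6E,8E)-3,7-dimethyl-9-[(1R)-2,6,6-trimethylcyclohex-2-en-1-yl]nona-2,4,6,8-tetraenenitrile | CC1=CCCC(C)(C)[C@H]1/C=C/C(C)=C/C=C/C(C)=C/C#N | intermediate
8 | N-diisobutylalumanyl aldimine of 9 | CC1=CCCC(C)(C)[C@H]1/C=C/C(C)=C/C=C/C(C)=C/C=N[Al](CC(C)C)CC(C)C | intermediate
9 | (R)-α-retinal, (2E,4E,6E,8E)-3,7-dimethyl-9-[(1R)-2,6,6-trimethylcyclohex-2-en-1-yl]nona-2,4,6,8-tetraenal | CC1=CCCC(C)(C)[C@H]1/C=C/C(C)=C/C=C/C(C)=C/C=O | intermediate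
10 | (6R)-6-[(1E,3E,5E,7E)-3,7-dimethyldeca-1,3,5,7-tetraen-9-yn-1-yl]-1,5,5-trimethylcyclohex-1-ene | CC1=CCCC(C)(C)[C@H]1/C=C/C(C)=C/C=C/C(C)=C/C#C | intermediate
11 | prop-2-yn-1-ol | C#CCO | starting material
12 | dimethylaluminium (2E)-3-(dimethylalumanyl)-2-methylprop-2-en-1-olate | C[Al](C)OC/C(C)=C/[Al](C)C | intermediate
13 | (2E)-3-iodo-2-methylprop-2-en-1-ol | OC/C(C)=C/I | intermediate
14 | (1E)-3-bromo-1-iodo-2-methylprop-1-ene | BrC/C(C)=C/I | intermediate
15 | diethyl [(2E)-3-iodo-2-methylprop-2-en-1-yl]phosphonate | CCOP(=O)(C/C(C)=C/I)OCC | intermediate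
16 | ethyl acetoacetate | CCOC(=O)CC(C)=O | starting material
17 | ethyl (2E)-3-{[(trifluoromethyl)sulfonyl]oxy}but-2-enoate | CCOC(=O)/C=C(\C)OS(=O)(=O)C(F)(F)F | intermediate
18 | (2E)-4-hydroxybut-2-en-2-yl trifluoromethanesulfonate | OC/C=C(\C)OS(=O)(=O)C(F)(F)F | intermediate
19 | β-cyclogeraniol, (2,6,6-trimethylcyclohex-1-en-1-yl)methanol | CC1=C(CO)C(C)(C)CCC1 | starting material
20 | [(1R,6R)-2,2,6-trimethyl-7-oxabicyclo[4.1.0]heptan-1-yl]methanol | C[C@@]12CCCC(C)(C)[C@]1(CO)O2 | intermediate
21 | (1S,6R)-2,2,6-trimethyl-7-oxabicyclo[4.1.0]heptane-1-carbaldehyde | C[C@@]12CCCC(C)(C)[C@]1(C=O)O2 | intermediate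
22 | (1R,6R)-1-ethynyl-2,2,6-trimethyl-7-oxabicyclo[4.1.0]heptane | C[C@@]12CCCC(C)(C)[C@]1(C#C)O2 | intermediate
23 | (2E)-3-methyl-5-[(1R,6R)-2,2,6-trimethyl-7-oxabicyclo[4.1.0]heptan-1-yl]pent-2-en-4-yn-1-ol | C[C@@]12CCCC(C)(C)[C@]1(C#C/C(C)=C/CO)O2 | intermediate
24 | bis[diethoxy(methyl)silyl] ether of 25 | C[C@@]1(O[Si](C)(OCC)OCC)CCCC(C)(C)C1=[C@]=C([H])/C(C)=C/CO[Si](C)(OCC)OCC | intermediate
25 | (2E)-5-[(2R)-2-hydroxy-2,6,6-trimethylcyclohexylidene]-3-methylpenta-2,4-dien-1-ol, allene axis aS (H-8 on the face of the C5 methyl group) | C[C@@]1(O)CCCC(C)(C)C1=[C@]=C([H])/C(C)=C/CO | intermediate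
26 | (2E)-3-[(2R,7aR)-4,4,7a-trimethyl-2,4,5,6,7,7a-hexahydro-1-benzofuran-2-yl]but-2-en-1-ol | OC/C=C(\C)[C@H]1C=C2C(C)(C)CCC[C@@]2(C)O1 | intermediate
27 | (2E)-3-[(2R,7aR)-4,4,7a-trimethyl-2,4,5,6,7,7a-hexahydro-1-benzofuran-2-yl]but-2-enal | O=C/C=C(\C)[C@H]1C=C2C(C)(C)CCC[C@@]2(C)O1 | intermediate
28 | (2R,7aR)-2-[(2E,4E,6E)-7-iodo-6-methylhepta-2,4,6-trien-2-yl]-4,4,7a-trimethyl-2,4,5,6,7,7a-hexahydro-1-benzofuran | I/C=C(C)/C=C/C=C(\C)[C@H]1C=C2C(C)(C)CCC[C@@]2(C)O1 | intermediate
29 | 2-[(1E,3E,5E,7E,9E)-4,8-dimethyl-10-[(1R)-2,6,6-trimethylcyclohex-2-en-1-yl]deca-1,3,5,7,9-pentaen-1-yl]-4,4,5,5-tetramethyl-1,3,2-dioxaborolane | CC1=CCCC(C)(C)[C@H]1/C=C/C(C)=C/C=C/C(C)=C/C=C/B1OC(C)(C)C(C)(C)O1 | intermediate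
30 | (5R,8R,6′R)-5,8-epoxy-5,8-dihydro-β,ε-carotene (CNP0168410.1) | CC1=CCCC(C)(C)[C@H]1/C=C/C(C)=C/C=C/C(C)=C/C=C/C=C(C)/C=C/C=C(\C)[C@H]1C=C2C(C)(C)CCC[C@@]2(C)O1 | target

Total step count: 19.
Longest linear sequence: 9 steps (19 → 20 → 21 → 22 → 23 → 25 → 26 → 27 → 28 → 30; steps 11 to 19).

Steps most likely to fail, each with one fallback:

1. Step 15, copper hydride SN2′ reduction. Hydride may be delivered syn to the epoxide oxygen (poor facial selectivity, giving the other allene axis and so the C8 epimer), or the alkyne may be semi-reduced without ring opening. The fallback gives up the allene relay and sets out from aldehyde 21. Horner–Wadsworth–Emmons olefination of 21 with triethyl 3-methyl-4-phosphonocrotonate (NaH, THF, 0 °C) should give ethyl (2E,4E)-3-methyl-5-[(1S,6R)-2,2,6-trimethyl-7-oxabicyclo[4.1.0]heptan-1-yl]penta-2,4-dienoate F1. A trace of HCl in CHCl3 at 0 °C should then trigger the 5,6-epoxide to 5,8-epoxide ring expansion (ionisation of C6–O, attack of the C5 oxygen on C8) to ethyl (2E)-3-[(2R,7aR)-4,4,7a-trimethyl-2,4,5,6,7,7a-hexahydro-1-benzofuran-2-yl]but-2-enoate F2 together with its (2S,7aR) epimer F3, which are separated by chromatography. Reduction of F2 with iBu2AlH (CH2Cl2, −78 °C) gives alcohol 26, where the route is rejoined. C8 is then fixed by separation and not by relay.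

2. Step 16, gold-catalysed ring closure. The Lewis-acidic metal may ionise the new doubly allylic C8–O bond (loss of configuration at C8) or divert the vinylallene into a Nazarov-type carbocyclisation. The fallback sets out from allenol 25 and closes the ring with an electrophile. N-Iodosuccinimide in CH2Cl2 at −20 °C should effect 5-endo iodoetherification to (2E)-3-[(2S,7aR)-3-iodo-4,4,7a-trimethyl-2,4,5,6,7,7a-hexahydro-1-benzofuran-2-yl]but-2-en-1-ol F4; the C8 substituents are spectators of the closure, so the same spatial arrangement at C8 results (the descriptor changes only because of the iodine). Bu3SnH with catalytic Pd(PPh3)4 in THF then removes the vinylic iodine and gives 26, where the route is rejoined.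

3. Step 19, one-flask hydroboration and coupling. Hydroboration may be incomplete, or the pentaenyl boronate may suffer protodeboronation or E/Z isomerisation before it couples. The fallback sets out from aldehyde 9 and uses a tin partner under neutral conditions. Takai-type stannylolefination of 9 (Bu3SnCHBr2, CrCl2, LiI, THF/DMF, rt, dark) should give tributyl[(1E,3E,5E,7E,9E)-4,8-dimethyl-10-[(1R)-2,6,6-trimethylcyclohex-2-en-1-yl]deca-1,3,5,7,9-pentaen-1-yl]stannane F5. Stille coupling of F5 with iodide 28 (Pd2(dba)3, AsPh3, N-methylpyrrolidone, rt, dark) forms the same C14–C15 bond and gives 30 directly.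

Further compounds
F1 | step 15 | ethyl (2E,4E)-3-methyl-5-[(1S,6R)-2,2,6-trimethyl-7-oxabicyclo[4.1.0]heptan-1-yl]penta-2,4-dienoate | C[C@@]12CCCC(C)(C)[C@]1(/C=C/C(C)=C/C(=O)OCC)O2
F2 | step 15 | ethyl (2E)-3-[(2R,7aR)-4,4,7a-trimethyl-2,4,5,6,7,7a-hexahydro-1-benzofuran-2-yl]but-2-enoate | CCOC(=O)/C=C(\C)[C@H]1C=C2C(C)(C)CCC[C@@]2(C)O1
F3 | step 15 | ethyl (2E)-3-[(2S,7aR)-4,4,7a-trimethyl-2,4,5,6,7,7a-hexahydro-1-benzofuran-2-yl]but-2-enoate | CCOC(=O)/C=C(\C)[C@@H]1C=C2C(C)(C)CCC[C@@]2(C)O1
F4 | step 16 | (2E)-3-[(2S,7aR)-3-iodo-4,4,7a-trimethyl-2,4,5,6,7,7a-hexahydro-1-benzofuran-2-yl]but-2-en-1-ol | IC1=C2C(C)(C)CCC[C@@]2(C)O[C@H]1/C(C)=C/CO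
F5 | step 19 | tributyl[(1E,3E,5E,7E,9E)-4,8-dimethyl-10-[(1R)-2,6,6-trimethylcyclohex-2-en-1-yl]deca-1,3,5,7,9-pentaen-1-yl]stannane | CC1=CCCC(C)(C)[C@H]1/C=C/C(C)=C/C=C/C(C)=C/C=C/[Sn](CCCC)(CCCC)CCCC
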